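Numbering: O1, C2, C3, C3a, C4–C7, C7a; ring A is the six-membered dienone, ring B the dihydrofuran, ring C the trimethoxyphenyl group. The target comes from its C2 epimer by cis-to-trans epimerisation.
The C2 epimer comes from a 3a-allyl-5-methoxy cross-conjugated dienone by a Cope [3,3] shift. The array allyl–C5–C4=C3a is the 1,5-diene image of allyl–C3a–C4=C5, so the C5 quaternary centre is taken from C3a on the same face of ring A.
The 3a-allyl dienone is cut in ring B at C3–C3a and O1–C2. This gives (Z)-isoelemicin and the p-quinone monoketal of 2-allyl-4,5-dimethoxyphenol, joined by an enantioselective cationic formal [3+2] cycloaddition.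
Enabling feature: the vinylogous ester O1–C7a=C7–C6=O, with the C5 methoxy group para to C7a, shows ring A to be a 1,2,4-trioxygenated benzene at the quinone level. Its cation is electrophilic at C3a and nucleophilic at the oxygen on C7a, a C–C–O three-atom partner for a styrene.
Ring order: rings A and C are bought as benzene rings; ring B is the only ring made and the last one closed.

Key step: step 5

Assumption: the sense of induction of the chiral counteranion in step 5 cannot be derived from precedent. The enantiomer of the acid whose ion pair leaves the required face open is taken.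

Step 1
Reactants: 1 3,4-dimethoxyphenol; 2 allyl bromide
Product: 3 4-(allyloxy)-1,2-dimethoxybenzene
Conditions: K2CO3, acetone, reflux
Reagents that add atoms: none
Why: Williamson ether synthesis, in which the phenoxide of 1 displaces bromide from the unhindered allylic halide 2 at oxygen under mild, polar aprotic conditions.

Step 2
Reactants: 3 4-(allyloxy)-1,2-dimethoxybenzene
Product: 4 2-allyl-4,5-dimethoxyphenol
Conditions: N,N-diethylaniline, 190 °C
Reagents that add atoms: none
Why: Aromatic Claisen rearrangement, in which the [3,3] shift should go to the free ortho position rather than to the one squeezed between two oxygen substituents, and tautomerisation restores the phenol.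

Step 3
Reactants: 4 2-allyl-4,5-dimethoxyphenol
Product: 5 2-allyl-4,4,5-trimethoxycyclohexa-2,5-dien-1-one
Conditions: PhI(OAc)2, MeOH, 0 °C
Reagents that add atoms: methanol, CO
Why: Oxidative dearomatisation of a p-methoxyphenol with a trivalent iodine reagent, in which loss of PhI gives a cation best stabilised at the methoxy-bearing para carbon, methanol captures it to give the p-quinone monoketal, and the isolated allyl group is not touched.

Step 4
Reactants: 6 5-iodo-1,2,3-trimethoxybenzene; 7 (Z)-prop-1-en-1-ylboronic acid
Product: 8 (Z)-isoelemicin, 1,2,3-trimethoxy-5-[(Z)-prop-1-en-1-yl]benzene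
Conditions: Pd(PPh3)4 (3 mol %), K2CO3, DME/H2O, 60 °C
Reagents that add atoms: none
Why: Suzuki–Miyaura coupling, in which oxidative addition of zerovalent palladium into the aryl iodide, transmetalation and reductive elimination proceed with retention of olefin geometry, so the Z configuration of 7 is carried into 8.

Step 5
Reactants: 5 2-allyl-4,4,5-trimethoxycyclohexa-2,5-dien-1-one; 8 (Z)-isoelemicin
Product: 11 (2R,3S,3aS)-3a-allyl-5-methoxy-3-methyl-2-(3,4,5-trimethoxyphenyl)-3,3a-dihydro-1-benzofuran-6(2H)-one, via phenoxenium ion 9 (not isolated), via C6 dimethyl ketal 10 (not isolated)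
Conditions: IDPi acid (imidodiphosphorimidate from two 3,3'-diaryl-BINOL units, aryl = 3,5-(CF3)2C6H3, N-triflyl; 5 mol %, used as whichever enantiomer delivers 11), CH2Cl2, −78 to −40 °C; then H2O, THF, 0 °C
Reagents that add atoms: water, O
Why: Proposed new method: the confined chiral acid ionises ketal 5 to the O-methylated quinone (phenoxenium) cation 9 held in a contact ion pair, the beta-carbon of Z-styrene 8 attacks its allyl-bearing carbon (future C3a), the carbonyl oxygen on C7a captures the trimethoxybenzyl cation at C2, the methanol released at the start adds at C6 to give neutral 10 and return the proton, and added water unmasks the C6 ketone. The closest known reactions are the racemic acid-induced [5+2]/[3+2] cycloaddition of p-quinone monoketals with propenylbenzenes, which already makes 3a-allyl hydrobenzofuranones of this family, and the asymmetric intermolecular Prins reaction of styrenes with oxocarbenium ion pairs under confined imidodiphosphate-type acids; only their combination, absolute control by the counteranion, is new. It joins two carbons of like polarity (a phenol ortho-carbon and a styrene beta-carbon are both nucleophiles) because 5 stores the two-electron oxidation, and it closes one ring, ring B, by an intermolecular C3–C3a bond followed by 5-exo-trig attack of O1 on the benzylic cation, whose cationic C2–aryl bond stays outside the ring. C3a is set by the chiral anion, which leaves one face of planar 9 open; C3 is set relative to C3a by endo stacking of the electron-rich ring C over cationic ring A, which for a Z-olefin also places the methyl group endo and therefore anti to the allyl group; C2 is set by least-motion suprafacial collapse on the same olefin face, reinforced by the aryl group avoiding the 3a-allyl group, which gives the 2,3-cis product. The step needs regioselectivity for C3a over C7, secured by the C6 methoxy group, whose enol-ether donation deactivates C7 while C3a is the vinylogous terminus of the C5 oxocarbenium ion; it needs chemoselectivity for the conjugated, aryl-activated olefin over the isolated allyl group; and it needs periselectivity, which is expected because carbon closure at C7 is reversible under the same acid and should drain to the oxygen-closed ring. Low temperature and a catalytic, confined acid should keep 8 from isomerising before it reacts.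

Step 6
Reactants: 11 (2R,3S,3aS)-3a-allyl-5-methoxy-3-methyl-2-(3,4,5-trimethoxyphenyl)-3,3a-dihydro-1-benzofuran-6(2H)-one
Product: 12 (2R,3S,5R)-5-allyl-5-methoxy-3-methyl-2-(3,4,5-trimethoxyphenyl)-3,5-dihydro-1-benzofuran-6(2H)-one
Conditions: PhMe (degassed), 2,6-di-tert-butyl-4-methylphenol (cat.), 110 °C, sealed tube, base-washed glass, stopped as soon as 11 is consumed
Reagents that add atoms: none
Why: Cope rearrangement, known for 3a-allyl hydrobenzofuranones of this family, in which the CH2=CH–CH2–C3a–C4=C5 1,5-diene moves the allyl group suprafacially from C3a to C5 on the same face of ring A, so the S centre at C3a is traded for the R quaternary centre at C5, driven by relief of the crowded C3/C3a pair and formation of the planar, linearly conjugated 7a-alkoxy dienone.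

Step 7
Reactants: 12 (2R,3S,5R)-5-allyl-5-methoxy-3-methyl-2-(3,4,5-trimethoxyphenyl)-3,5-dihydro-1-benzofuran-6(2H)-one
Product: 13 (2S,3S,5R)-5-allyl-5-methoxy-3-methyl-2-(3,4,5-trimethoxyphenyl)-3,5-dihydro-1-benzofuran-6(2H)-one
Conditions: MsOH (5 mol %), CH2Cl2, −20 to 0 °C; aq. NaHCO3
Reagents that add atoms: none
Why: Acid-catalysed benzylic epimerisation, known for 2-aryl-2,3-dihydrobenzofuran neolignans, in which protonation of the vinylogous ester at the C6 oxygen makes O1 a leaving group, reversible heterolysis of C2–O1 gives a trimethoxybenzyl cation that re-closes, and the equilibrium should settle on the less strained 2,3-trans isomer (2S) while C3 and C5 are not involved.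

Compound list
1 | 3,4-dimethoxyphenol | COc1ccc(O)cc1OC | starting material
2 | allyl bromide | C=CCBr | starting material
3 | 4-(allyloxy)-1,2-dimethoxybenzene | C=CCOc1ccc(OC)c(OC)c1 | intermediate
4 | 2-allyl-4,5-dimethoxyphenol | C=CCc1cc(OC)c(OC)cc1O | intermediate
5 | 2-allyl-4,4,5-trimethoxycyclohexa-2,5-dien-1-one (p-quinone monoketal) | C=CCC1=CC(OC)(OC)C(OC)=CC1=O | intermediate
6 | 5-iodo-1,2,3-trimethoxybenzene | COc1cc(I)cc(OC)c1OC | starting material
7 | (Z)-prop-1-en-1-ylboronic acid | C/C=C\B(O)O | starting material
8 | (Z)-isoelemicin, 1,2,3-trimethoxy-5-[(Z)-prop-1-en-1-yl]benzene | C/C=C\c1cc(OC)c(OC)c(OC)c1 | intermediate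
9 | 2-allyl-4,5-dimethoxyphenoxenium ion (O-methylated 2-allyl-5-methoxy-1,4-benzoquinone), paired with the catalyst anion | C=CCC1=CC(=[O+]C)C(OC)=CC1=O | intermediate
10 | (2R,3S,3aS)-3a-allyl-5,6,6-trimethoxy-3-methyl-2-(3,4,5-trimethoxyphenyl)-2,3,3a,6-tetrahydro-1-benzofuran | C=CC[C@]12C=C(OC)C(OC)(OC)C=C1O[C@@H](c1cc(OC)c(OC)c(OC)c1)[C@H]2C | intermediate
11 | (2R,3S,3aS)-3a-allyl-5-methoxy-3-methyl-2-(3,4,5-trimethoxyphenyl)-3,3a-dihydro-1-benzofuran-6(2H)-one (aryl and methyl cis, allyl on the opposite face) | C=CC[C@]12C=C(OC)C(=O)C=C1O[C@@H](c1cc(OC)c(OC)c(OC)c1)[C@H]2C | intermediate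
12 | (2R,3S,5R)-5-allyl-5-methoxy-3-methyl-2-(3,4,5-trimethoxyphenyl)-3,5-dihydro-1-benzofuran-6(2H)-one (2,3-cis, allyl on the opposite face) | C=CC[C@@]1(OC)C=C2C(=CC1=O)O[C@@H](c1cc(OC)c(OC)c(OC)c1)[C@H]2C | intermediate
13 | (2S,3S,5R)-5-allyl-5-methoxy-3-methyl-2-(3,4,5-trimethoxyphenyl)-3,5-dihydro-1-benzofuran-6(2H)-one (2,3-trans, allyl on the face of the aryl group) | C=CC[C@@]1(OC)C=C2C(=CC1=O)O[C@H](c1cc(OC)c(OC)c(OC)c1)[C@H]2C | target

Total step count: 7
Longest linear sequence: 6 (steps 1, 2, 3, 5, 6, 7)

Steps most likely to fail

Step 5. Three things may go wrong. Facial discrimination inside the ion pair may be weak. The acid may isomerise the olefin from Z to E before the C–C bond forms, which would invert the C3/C3a relationship. The benzylic cation may also persist in carbon closure at C7. The fallback uses known chemistry, sets out from 5 and comes back at 11.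
- Mild aqueous acid (oxalic acid, THF/H2O) hydrolyses the ketal to 2-allyl-5-methoxy-1,4-benzoquinone F1.
- F1 and 8 are combined in CH2Cl2 at −78 °C with the stoichiometric chiral tetravalent titanium Lewis acid made from TiCl4, Ti(OiPr)4 and TADDOL, where the ligand enantiomer is chosen to give F2. This is the known enantioselective [5+2] cycloaddition of 2-methoxy-1,4-benzoquinones with propenylbenzenes.
- Chelation at the C4 carbonyl and the methoxy group directs the styrene to the allyl-bearing carbon. The product is 5-allyl-3-hydroxy-6-endo-methyl-7-endo-(3,4,5-trimethoxyphenyl)bicyclo[3.2.1]oct-3-ene-2,8-dione F2.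
- O-Methylation (MeI, K2CO3, acetone) gives 5-allyl-3-methoxy-6-endo-methyl-7-endo-(3,4,5-trimethoxyphenyl)bicyclo[3.2.1]oct-3-ene-2,8-dione F3.
- The known acid-induced rearrangement of such bicyclooctenediones (p-TsOH, CH2Cl2) breaks the C1–C7 bond and closes ring B through the bridge carbonyl oxygen, with retention at the benzylic carbon, to give 11.

Step 6. The [3,3] equilibrium may stay on the side of the cross-conjugated dienone. The product may also go on by a retro-Claisen shift of the allyl group to the C6 oxygen, with aromatisation of ring A. The fallback sets out from 10 and comes back at 12.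
- Step 5 is quenched with Et3N instead of water, so that ketal 10 is isolated.
- Heating 10 in toluene over K2CO3 runs the Cope shift at the ketal level, where no carbonyl oxygen exists for the retro-Claisen channel. This gives (2R,3S,5R)-5-allyl-5,6,6-trimethoxy-3-methyl-2-(3,4,5-trimethoxyphenyl)-2,3,5,6-tetrahydro-1-benzofuran F4.
- Brief treatment with aqueous oxalic acid in THF at 0 °C hydrolyses the ketal to 12 without thermal stress on the dienone.

Step 7. The protonated dienone may undergo charge-accelerated migration of the allyl group with aromatisation of ring A. The open benzylic cation may also lose the C3 proton, which would erase the C3 centre. The fallback sets out from 12 and comes back at 13, and it inverts C2 stereospecifically without acid.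
- LiOH in THF/H2O opens ring B at the other C–O bond by addition–elimination at C7a, leaving the C2 configuration untouched. This gives (6R)-6-allyl-3-hydroxy-4-[(1R,2S)-1-hydroxy-1-(3,4,5-trimethoxyphenyl)propan-2-yl]-6-methoxycyclohexa-2,4-dien-1-one F5.
- An intramolecular Mitsunobu reaction (PPh3, DIAD, THF, 0 °C), with the vinylogous acid as the nucleophile, re-closes O1–C2 with inversion at C2 to give 13.

Further compounds
F1 | step 5 | 2-allyl-5-methoxy-1,4-benzoquinone | C=CCC1=CC(=O)C(OC)=CC1=O
F2 | step 5 | 5-allyl-3-hydroxy-6-endo-methyl-7-endo-(3,4,5-trimethoxyphenyl)bicyclo[3.2.1]oct-3-ene-2,8-dione | C=CC[C@]12C=C(O)C(=O)[C@H](C1=O)[C@@H](c1cc(OC)c(OC)c(OC)c1)[C@H]2C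
F3 | step 5 | 5-allyl-3-methoxy-6-endo-methyl-7-endo-(3,4,5-trimethoxyphenyl)bicyclo[3.2.1]oct-3-ene-2,8-dione | C=CC[C@]12C=C(OC)C(=O)[C@H](C1=O)[C@@H](c1cc(OC)c(OC)c(OC)c1)[C@H]2C
F4 | step 6 | (2R,3S,5R)-5-allyl-5,6,6-trimethoxy-3-methyl-2-(3,4,5-trimethoxyphenyl)-2,3,5,6-tetrahydro-1-benzofuran | C=CC[C@@]1(OC)C=C2C(=CC1(OC)OC)O[C@@H](c1cc(OC)c(OC)c(OC)c1)[C@H]2C
F5 | step 7 | (6R)-6-allyl-3-hydroxy-4-[(1R,2S)-1-hydroxy-1-(3,4,5-trimethoxyphenyl)propan-2-yl]-6-methoxycyclohexa-2,4-dien-1-one | C=CC[C@@]1(OC)C=C([C@H](C)[C@@H](O)c2cc(OC)c(OC)c(OC)c2)C(O)=CC1=O
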